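**Plan**

1. Retrosynthesis: the three aryl–prenyl C–C bonds (at C8, C5' and C6'; B ring numbered as in quercetin, 3',4'-diOH) are cut together and traced back to O–allyl bonds at O5, O4' and O3'. The five O–C bonds then lead back to quercetin.
2. Enabling feature: every prenylated carbon is ortho or para to a phenol oxygen (C8 para to O5 in ring A, C5' ortho to O4' and C6' para to O3' in ring B), and C4=O sits peri to O5. The target is therefore a threefold [3,3]-isomer of a tri-O-allyl quercetin.
3. Forward: no ring is built; rings A, B and C come intact from quercetin. The oxygens are sorted (catechol ketal, 3,7-MOM, ketal off, O4' tertiary propargyl, O3'/O5 prenyl, Lindlar), then one flask moves all three allyl groups from O to C, then the MOM groups are removed.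
4. The relay copies the biosynthetic late-stage prenyl transfer onto the finished flavonol. The usual plan (prenylated acetophenone plus prenylated benzaldehyde, chalcone, oxidative cyclisation) is kept only as a fallback.
5. Stereochemistry: none to set. The target has no stereocentre and no stable axis, and each prenyl alkene carries two methyl groups.

Key step: step 7

Remark: the target SMILES holds no stereodescriptor and the molecule is achiral, so "single enantiomer" calls for regiocontrol only. C5' and C6' of the quercetin numbering used here are C3' and C2' of the systematic name.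

**Step 1**
Reactants: 1 quercetin; 2 dichlorodiphenylmethane
Product: 3 3',4'-O-(diphenylmethylene)quercetin
Conditions: Ph2CCl2 (1.5 equiv), Ph2O, 175 °C, 30 min
Reagents that add atoms: dichlorodiphenylmethane ClC(Cl)(c1ccccc1)c1ccccc1
Why: Ketalisation with a gem-dichloride, in which only the vicinal 3',4'-diol can close the five-membered 2,2-diphenyl-1,3-benzodioxole, so the three isolated hydroxyls stay free.

**Step 2**
Reactants: 3 3',4'-O-(diphenylmethylene)quercetin; 4 chloromethyl methyl ether
Product: 5 3,7-bis-O-(methoxymethyl)-3',4'-O-(diphenylmethylene)quercetin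
Conditions: MOMCl (2.4 equiv), K2CO3, acetone, reflux
Reagents that add atoms: chloromethyl methyl ether COCCl
Why: Williamson etherification takes the two acidic hydroxyls O7–H and O3–H, while O5–H, chelated to C4=O, is not alkylated under carbonate conditions.

**Step 3**
Reactants: 5 3,7-bis-O-(methoxymethyl)-3',4'-O-(diphenylmethylene)quercetin
Product: 6 3,7-bis-O-(methoxymethyl)quercetin
Conditions: H2 (1 atm), 10% Pd/C, THF/EtOH, rt
Reagents that add atoms: none
Why: Catalytic hydrogenolysis cleaves the doubly benzylic ketal C–O bonds and leaves the MOM acetals and the chromone alone; it is placed before any alkene or alkyne enters the molecule.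

**Step 4**
Reactants: 6 3,7-bis-O-(methoxymethyl)quercetin; 7 3-chloro-3-methylbut-1-yne
Product: 8 4'-O-(2-methylbut-3-yn-2-yl)-3,7-bis-O-(methoxymethyl)quercetin
Conditions: 7 (1.1 equiv), CuCl2·2H2O (1 mol %), DBU (1.2 equiv), MeCN, 0 °C
Reagents that add atoms: 3-chloro-3-methylbut-1-yne CC(C)(Cl)C#C
Why: Copper-catalysed propargylic etherification of a phenoxide, in which O4'–H (para-conjugated to the C2=C3–C4=O enone) is the most acidic free phenol and is ionised first, so a single tertiary ether should form at O4', as in the known 4'-selective alkylation of 3,7-protected quercetin.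

**Step 5**
Reactants: 8 4'-O-(2-methylbut-3-yn-2-yl)-3,7-bis-O-(methoxymethyl)quercetin; 9 prenyl bromide (1-bromo-3-methylbut-2-ene)
Product: 10 5,3'-di-O-prenyl-4'-O-(2-methylbut-3-yn-2-yl)-3,7-bis-O-(methoxymethyl)quercetin
Conditions: 9 (3 equiv), K2CO3 (4 equiv), DMF, 45 °C
Reagents that add atoms: prenyl bromide CC(C)=CCBr
Why: Williamson etherification with an allylic bromide, in which O3'–H reacts readily and the chelated O5–H follows at slightly raised temperature, which the thermally robust propargyl ether tolerates.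

**Step 6**
Reactants: 10 5,3'-di-O-prenyl-4'-O-(2-methylbut-3-yn-2-yl)-3,7-bis-O-(methoxymethyl)quercetin
Product: 11 5,3'-di-O-prenyl-4'-O-(2-methylbut-3-en-2-yl)-3,7-bis-O-(methoxymethyl)quercetin
Conditions: H2 (1 atm), Lindlar catalyst, quinoline, EtOAc, rt
Reagents that add atoms: none
Why: Lindlar semihydrogenation stops at the terminal alkene and spares the trisubstituted prenyl alkenes and the chromone, so the heat-sensitive 1,1-dimethylallyl ether is unmasked only one step before it is used.

**Step 7**
Reactants: 11 5,3'-di-O-prenyl-4'-O-(2-methylbut-3-en-2-yl)-3,7-bis-O-(methoxymethyl)quercetin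
Product: 16 3,7-bis-O-(methoxymethyl)broussoflavonol G, via 5'-C-prenyl phenol 12 (not isolated), via A-ring C6 dienone 13 (not isolated), via 8,5'-di-C-prenyl phenol 14 (not isolated), via B-ring C2' dienone 15 (not isolated)
Conditions: Eu(fod)3 (15 mol %), NaHCO3, 1,2-dichlorobenzene (degassed), 85 °C, then 180 °C (sealed tube, Ar)
Reagents that add atoms: none
Why: Three [3,3] relays run in one flask: the tertiary O4' ether undergoes an aromatic ortho-Claisen shift to C5' (12); Eu(III) chelated between O5 and C4=O sends the O5 prenyl group to C6 (dienone 13) and on by Cope shift across C6–C7=C8 to C8 (14); at 180 °C the O3' prenyl group goes to C2' (dienone 15) and on by Cope shift across C2'–C1'=C6' to C6', each sequence ending in enolisation to the phenol. The closest known reaction types are the thermal Claisen rearrangement of aryl 1,1-dimethylallyl ethers, the Eu(fod)3-catalysed para-Claisen–Cope rearrangement of 5-O-prenylflavonoids and the thermal para-Claisen–Cope rearrangement of aryl prenyl ethers. No ring is closed and no stereocentre survives, since the sp3 carbons of 13 and 15 are erased on rearomatisation. The step needs the right carbon and a linear 3,3-dimethylallyl group at each site: one allyl inversion from the tertiary ether and two successive inversions on each para path all end in the linear group. Site control comes from the substrate: C5' is the only free ortho carbon of O4', C8 and C6' are the only para carbons of O5 and O3', and the sp3 carbons of 13 and 15 are crowded (in 15 wedged between the chromone and C3'=O), which should favour the Cope shift over enolisation in the non-basic medium. The three phenols set free are those of the target, so O5, O3' and O4' need no later deprotection.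

**Step 8**
Reactants: 16 3,7-bis-O-(methoxymethyl)broussoflavonol G
Product: 17 broussoflavonol G
Conditions: conc. HCl (cat.), MeOH, 40 °C, Ar
Reagents that add atoms: none
Why: Acid-catalysed acetal cleavage (MOM deprotection by transacetalisation to methanol) of the enol and aryl MOM groups should be fast under conditions too mild to protonate the trisubstituted prenyl alkenes, which is the usual end-game for ortho-prenylated polyphenols.

**Compound list**

1 | quercetin, 2-(3,4-dihydroxyphenyl)-3,5,7-trihydroxychromen-4-one | O=c1c(O)c(-c2ccc(O)c(O)c2)oc2cc(O)cc(O)c12 | starting material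
2 | dichlorodiphenylmethane | ClC(Cl)(c1ccccc1)c1ccccc1 | starting material
3 | 3',4'-O-(diphenylmethylene)quercetin, 2-(2,2-diphenyl-1,3-benzodioxol-5-yl)-3,5,7-trihydroxychromen-4-one | O=c1c(O)c(-c2ccc3c(c2)OC(c2ccccc2)(c2ccccc2)O3)oc2cc(O)cc(O)c12 | intermediate
4 | chloromethyl methyl ether | COCCl | starting material
5 | 3,7-bis-O-(methoxymethyl)-3',4'-O-(diphenylmethylene)quercetin (5-OH free) | O=c1c(OCOC)c(-c2ccc3c(c2)OC(c2ccccc2)(c2ccccc2)O3)oc2cc(OCOC)cc(O)c12 | intermediate
6 | 3,7-bis-O-(methoxymethyl)quercetin (5-, 3'- and 4'-OH free) | O=c1c(OCOC)c(-c2ccc(O)c(O)c2)oc2cc(OCOC)cc(O)c12 | intermediate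
7 | 3-chloro-3-methylbut-1-yne | CC(C)(Cl)C#C | starting material
8 | 4'-O-(2-methylbut-3-yn-2-yl)-3,7-bis-O-(methoxymethyl)quercetin (5- and 3'-OH free) | O=c1c(OCOC)c(-c2ccc(OC(C)(C)C#C)c(O)c2)oc2cc(OCOC)cc(O)c12 | intermediate
9 | prenyl bromide, 1-bromo-3-methylbut-2-ene | CC(C)=CCBr | starting material
10 | 5,3'-di-O-prenyl-4'-O-(2-methylbut-3-yn-2-yl)-3,7-bis-O-(methoxymethyl)quercetin | O=c1c(OCOC)c(-c2ccc(OC(C)(C)C#C)c(OCC=C(C)C)c2)oc2cc(OCOC)cc(OCC=C(C)C)c12 | intermediate
11 | 5,3'-di-O-prenyl-4'-O-(2-methylbut-3-en-2-yl)-3,7-bis-O-(methoxymethyl)quercetin | O=c1c(OCOC)c(-c2ccc(OC(C)(C)C=C)c(OCC=C(C)C)c2)oc2cc(OCOC)cc(OCC=C(C)C)c12 | intermediate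
12 | 5'-C-prenyl-5,3'-di-O-prenyl-3,7-bis-O-(methoxymethyl)quercetin (4'-OH free; formed in the flask in step 7) | O=c1c(OCOC)c(-c2cc(CC=C(C)C)c(O)c(OCC=C(C)C)c2)oc2cc(OCOC)cc(OCC=C(C)C)c12 | intermediate
13 | A-ring C6 dienone: 12 with the O5 prenyl group moved to C6 as a 2-methylbut-3-en-2-yl group, C5=O, ring double bonds C7=C8 and C8a=C4a, sp3 C6 racemic (formed in the flask in step 7) | O=C1C(OCOC)=C(c3cc(CC=C(C)C)c(O)c(OCC=C(C)C)c3)OC2=C1C(=O)C(C(C)(C)C=C)C(OCOC)=C2 | intermediate
14 | 8,5'-di-C-prenyl-3'-O-prenyl-3,7-bis-O-(methoxymethyl)quercetin (5- and 4'-OH free; formed in the flask in step 7) | O=c1c(OCOC)c(-c2cc(CC=C(C)C)c(O)c(OCC=C(C)C)c2)oc2c(CC=C(C)C)c(OCOC)cc(O)c12 | intermediate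
15 | B-ring C2' dienone: 14 with the O3' prenyl group moved to C2' as a 2-methylbut-3-en-2-yl group, C3'=O, ring double bonds C1'=C6' and C4'=C5', sp3 C2' racemic (formed in the flask in step 7) | O=c1c(OCOC)c(C3=CC(CC=C(C)C)=C(O)C(=O)C3C(C)(C)C=C)oc2c(CC=C(C)C)c(OCOC)cc(O)c12 | intermediate
16 | 3,7-bis-O-(methoxymethyl)broussoflavonol G | O=c1c(OCOC)c(-c2cc(O)c(O)c(CC=C(C)C)c2CC=C(C)C)oc2c(CC=C(C)C)c(OCOC)cc(O)c12 | intermediate
17 | broussoflavonol G, 8,5',6'-tri-C-prenylquercetin | O=c1c(O)c(-c2cc(O)c(O)c(CC=C(C)C)c2CC=C(C)C)oc2c(CC=C(C)C)c(O)cc(O)c12 | target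

**Step count and risks**

Total step count: 8. Longest linear sequence: 8 steps (from quercetin 1).

**1. Step 7 (key step).** In ring B the dienone 15 may enolise to the 2'-(1,1-dimethylallyl) phenol faster than it undergoes the Cope shift. The ortho-prenyl phenols formed in the 85 °C stage may also cyclise to chromans during the 180 °C stage.

The fallback gives up the late B-ring relay, makes the C6'–prenyl bond by cross-coupling on a benzaldehyde and builds ring C by Claisen–Schmidt condensation and Algar–Flynn–Oyamada oxidation. It sets out from 7 (with commercial 2-bromo-4,5-dihydroxybenzaldehyde; the ketone half comes from 9 and commercial 2,4,6-trihydroxyacetophenone) and comes back to the route at 17.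

- Aldehyde half: 2-bromo-4,5-dihydroxybenzaldehyde is etherified with 7 (CuCl2 cat., DBU, MeCN, 0 °C) at the 4-OH para to the formyl group to give 2-bromo-5-hydroxy-4-(2-methylbut-3-yn-2-yloxy)benzaldehyde F1. Lindlar reduction should give 2-bromo-5-hydroxy-4-(2-methylbut-3-en-2-yloxy)benzaldehyde F2. Its ortho-Claisen rearrangement (toluene, 110 °C) can only reach C3 and should give 2-bromo-4,5-dihydroxy-3-(3-methylbut-2-enyl)benzaldehyde F3. Protection with 4 and i-Pr2NEt gives 2-bromo-4,5-bis(methoxymethoxy)-3-(3-methylbut-2-enyl)benzaldehyde F4. Stille coupling with tributyl(3-methylbut-2-enyl)stannane (Pd(PPh3)4, DMF, 90 °C) places the second prenyl group at the brominated carbon and should give 4,5-bis(methoxymethoxy)-2,3-bis(3-methylbut-2-enyl)benzaldehyde F5.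
- Ketone half: 2,4,6-trihydroxyacetophenone is C-prenylated with 9 (DBU, THF) to 1-[2,4,6-trihydroxy-3-(3-methylbut-2-enyl)phenyl]ethanone F6. Protection with 4 (i-Pr2NEt) at the two less hindered hydroxyls gives 1-[2-hydroxy-4,6-bis(methoxymethoxy)-3-(3-methylbut-2-enyl)phenyl]ethanone F7.
- Union: condensation of F7 with F5 (KOH, EtOH, rt) should give (E)-1-[2-hydroxy-4,6-bis(methoxymethoxy)-3-(3-methylbut-2-enyl)phenyl]-3-[4,5-bis(methoxymethoxy)-2,3-bis(3-methylbut-2-enyl)phenyl]prop-2-en-1-one F8. Oxidative cyclisation (H2O2, NaOH, MeOH, 0 °C) through the hydroxyl next to the prenyl group should give 5,7,3',4'-tetrakis-O-(methoxymethyl)broussoflavonol G F9. The acid methanolysis of step 8 then gives 17.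

**2. Step 4.** Site selectivity between O4' and O3' may be lost, the catechol may be etherified twice, or turnover may be slow because the free catechol binds the copper catalyst.

The fallback reverses the order and the selectivity principle; it sets out from 6 and comes back at 10. The trianion of 6 (NaH, 3.3 equiv, DMSO, rt) is alkylated by one equivalent of 9 at its most nucleophilic, least delocalised oxygen O3', to give 3'-O-prenyl-3,7-bis-O-(methoxymethyl)quercetin F10. The only unchelated phenol left, O4'–H, is then etherified with 7 (CuCl2 cat., DBU, MeCN, 0 °C) to give 3'-O-prenyl-4'-O-(2-methylbut-3-yn-2-yl)-3,7-bis-O-(methoxymethyl)quercetin F11. Prenylation of O5 with 9 (K2CO3, DMF, 45 °C) joins the route at 10.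

**3. Step 5.** Etherification of the chelated O5–H may stay incomplete, and forcing the conditions may bring C-prenylation of the electron-rich A ring.

The fallback is a Mitsunobu etherification of 8 with 3-methylbut-2-en-1-ol (PPh3, DIAD, THF, 0 °C to rt). It activates the alcohol instead of the phenol, under neutral conditions, and should etherify O3' and O5 alike. It sets out from 8 and comes back at 10 without any new compound.

**Further compounds**

F1 | step 7 | 2-bromo-5-hydroxy-4-(2-methylbut-3-yn-2-yloxy)benzaldehyde | O=Cc1cc(O)c(OC(C)(C)C#C)cc1Br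
F2 | step 7 | 2-bromo-5-hydroxy-4-(2-methylbut-3-en-2-yloxy)benzaldehyde | O=Cc1cc(O)c(OC(C)(C)C=C)cc1Br
F3 | step 7 | 2-bromo-4,5-dihydroxy-3-(3-methylbut-2-enyl)benzaldehyde | O=Cc1cc(O)c(O)c(CC=C(C)C)c1Br
F4 | step 7 | 2-bromo-4,5-bis(methoxymethoxy)-3-(3-methylbut-2-enyl)benzaldehyde | O=Cc1cc(OCOC)c(OCOC)c(CC=C(C)C)c1Br
F5 | step 7 | 4,5-bis(methoxymethoxy)-2,3-bis(3-methylbut-2-enyl)benzaldehyde | O=Cc1cc(OCOC)c(OCOC)c(CC=C(C)C)c1CC=C(C)C
F6 | step 7 | 1-[2,4,6-trihydroxy-3-(3-methylbut-2-enyl)phenyl]ethanone | CC(=O)c1c(O)cc(O)c(CC=C(C)C)c1O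
F7 | step 7 | 1-[2-hydroxy-4,6-bis(methoxymethoxy)-3-(3-methylbut-2-enyl)phenyl]ethanone | CC(=O)c1c(OCOC)cc(OCOC)c(CC=C(C)C)c1O
F8 | step 7 | (E)-1-[2-hydroxy-4,6-bis(methoxymethoxy)-3-(3-methylbut-2-enyl)phenyl]-3-[4,5-bis(methoxymethoxy)-2,3-bis(3-methylbut-2-enyl)phenyl]prop-2-en-1-one | O=C(/C=C/c1cc(OCOC)c(OCOC)c(CC=C(C)C)c1CC=C(C)C)c1c(OCOC)cc(OCOC)c(CC=C(C)C)c1O
F9 | step 7 | 5,7,3',4'-tetrakis-O-(methoxymethyl)broussoflavonol G | O=c1c(O)c(-c2cc(OCOC)c(OCOC)c(CC=C(C)C)c2CC=C(C)C)oc2c(CC=C(C)C)c(OCOC)cc(OCOC)c12
F10 | step 4 | 3'-O-prenyl-3,7-bis-O-(methoxymethyl)quercetin | O=c1c(OCOC)c(-c2ccc(O)c(OCC=C(C)C)c2)oc2cc(OCOC)cc(O)c12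
F11 | step 4 | 3'-O-prenyl-4'-O-(2-methylbut-3-yn-2-yl)-3,7-bis-O-(methoxymethyl)quercetin | O=c1c(OCOC)c(-c2ccc(OC(C)(C)C#C)c(OCC=C(C)C)c2)oc2cc(OCOC)cc(O)c12
F0 | step 5 | none | none
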